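## Retrosynthetic overview

1. The target comes from removal of two silyl groups from a ring-enlarged 6-siloxycyclohex-2-enone.
2. The six-membered ring comes from an acyloin-type 1,2-shift (five to six) in a 1-(benzoyloxyacetyl)cyclopent-2-enyl silyl ether. The ring bond to CH(OBz) moves from the carbinol carbon to the side-chain C=O, which makes the C1–C6 bond, the tertiary carbinol C1 and the enone C=O.
3. The ketol comes from α-oxybenzoylation of a methyl ketone. That ketone comes from acetyl-anion addition (ethyl vinyl ether as the two-carbon unit) to a trans-5-benzoyloxy-4-siloxycyclopent-2-enone.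
4. The enone comes from α′-hydroxylation/benzoylation of silylated (S)-4-hydroxycyclopent-2-enone, the only source of chirality (relay C5 → C6 → carbinol carbon → C1).
5. Ring order: there is one carbocycle, bought as a five-membered ring and enlarged to the six-membered ring in the last step.

Assumption: (S)-4-hydroxycyclopent-2-en-1-one is bought enantiopure. Target numbering is C1 (tertiary carbinol), C2 (C=O), C3=C4, C5 (CHOH), C6 (CHOBz), C7 (CH2OBz).

## Route

Step 1
Reactants: 1 (S)-4-hydroxycyclopent-2-en-1-one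
Product: 2 (S)-4-[(tert-butyldimethylsilyl)oxy]cyclopent-2-en-1-one
Conditions: TBSCl, imidazole, CH2Cl2, 0 °C → rt
Reagents that add atoms: tert-butyldimethylsilyl chloride, CC(C)(C)[Si](C)(C)Cl
Why: Standard imidazole-mediated silyl ether formation masks the hydroxy group for the enolate and organolithium steps and does not touch the stereocentre (the later C5).

Step 2
Reactants: 2 (S)-4-[(tert-butyldimethylsilyl)oxy]cyclopent-2-en-1-one
Product: 5 (1S,5R)-5-[(tert-butyldimethylsilyl)oxy]-2-oxocyclopent-3-en-1-yl benzoate, via sodium dienolate 3 (not isolated), via sodium alkoxide 4 (not isolated)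
Conditions: NaN(SiMe3)2, THF, −78 °C; 3-phenyl-2-(phenylsulfonyl)oxaziridine, −78 °C; then BzCl, −78 → −20 °C
Reagents that add atoms: 3-phenyl-2-(phenylsulfonyl)oxaziridine, O=S(=O)(N1OC1c1ccccc1)c1ccccc1; benzoyl chloride, O=C(Cl)c1ccccc1
Why: Kinetic α′-deprotonation followed by Davis oxidation delivers oxygen to the dienolate face anti to the adjacent OTBS group, and the alkoxide is benzoylated in situ, so the new stereocentre (the later C6) is set trans to C–OTBS.

Step 3
Reactants: 5 (1S,5R)-5-[(tert-butyldimethylsilyl)oxy]-2-oxocyclopent-3-en-1-yl benzoate; 6 ethyl vinyl ether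
Product: 9 (1S,2R,5R)-2-acetyl-5-[(tert-butyldimethylsilyl)oxy]-2-hydroxycyclopent-3-en-1-yl benzoate, via (1-ethoxyvinyl)lithium 7 (not isolated), via lithium alkoxide adduct 8 (not isolated)
Conditions: 6, t-BuLi, THF, −78 → 0 °C; added to 5 + LaCl3·2LiCl, THF, −78 °C; then 1 M aq HCl, −78 → 0 °C
Reagents that add atoms: water, O
Why: Lanthanide-assisted 1,2-addition of an acyl-anion equivalent (α-lithiated enol ether) takes place anti to the neighbouring benzoyloxy group (steric and Felkin-type control), which puts the new C–C bond trans and the carbinol oxygen cis to OBz, and mild acid hydrolysis of the enol ether then unveils the methyl ketone.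

Step 4
Reactants: 9 (1S,2R,5R)-2-acetyl-5-[(tert-butyldimethylsilyl)oxy]-2-hydroxycyclopent-3-en-1-yl benzoate
Product: 12 (1S,2R,5R)-2-[2-(benzoyloxy)acetyl]-5-[(tert-butyldimethylsilyl)oxy]-2-hydroxycyclopent-3-en-1-yl benzoate, via ene-hydroxylamine 10 (not isolated), via alpha-benzoyloxy imine 11 (not isolated)
Conditions: MeNH–OBz·HCl, DMSO, 25 → 40 °C
Reagents that add atoms: N-methyl-O-benzoylhydroxylamine hydrochloride, CNOC(=O)c1ccccc1.Cl
Why: In this ketone α-oxyacylation with an O-acyl-N-alkylhydroxylamine, condensation, [3,3]-sigmatropic N–O to C–O transfer and hydrolysis place the benzoate on the only enolisable carbon (the CH3 group) under weakly acidic conditions that tolerate the free tertiary OH, the TBS ether and all stereocentres.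

Step 5
Reactants: 12 (1S,2R,5R)-2-[2-(benzoyloxy)acetyl]-5-[(tert-butyldimethylsilyl)oxy]-2-hydroxycyclopent-3-en-1-yl benzoate
Product: 15 [(1R,5R,6S)-6-(benzoyloxy)-1,5-dihydroxy-2-oxocyclohex-3-en-1-yl]methyl benzoate, via trimethylsilyl ether 13 (not isolated), via ring-enlarged bis-silyl ether 14 (not isolated)
Conditions: TMSNTf2 (1.25 equiv), 2,6-lutidine (1.05 equiv), CH2Cl2, −78 → 0 °C; then HF·pyridine, 0 °C → rt, same flask
Reagents that add atoms: none
Why: Proposed new method: a silylium-catalysed, non-chelated acyloin (α-ketol) ring enlargement of a 1-acylcyclopent-2-enyl silyl ether, in which the first equivalent of TMSNTf2 caps the tertiary OH (removing the H-bond or chelate that would enforce the cisoid O=C–C–O geometry) and the surplus 0.2 equiv silylates the side-chain C=O as a monodentate Lewis acid, so the two C–O dipoles stand anti (transoid) and CH2OBz points away from the ring face that carries OTBS; in this rotamer the ring bond from the carbinol carbon to CH(OBz) overlaps with π*(C=O) and shifts suprafacially with retention at the migrating carbon, placing the new C–OSi bond trans and CH2OBz cis to OBz, that is (R) at C1; this carbon rather than the vinyl carbon should migrate because the vinyl group left behind stabilises the developing siloxyallyl cation, and because all shifts are reversible under silylium catalysis while the conjugated six-membered enone is the thermodynamic sink; the siloxycarbenium ion then hands TMS+ on to close the cycle and HF·pyridine removes both silyl groups; the closest known reaction types are the base-induced (transoid) D-homoannulation of 17-hydroxy-20-keto steroids, including the 21-acyloxy series, and the Lewis-acid rearrangement of α-siloxy aldehydes to α-siloxy ketones.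

## Compound list

1 | (S)-4-hydroxycyclopent-2-en-1-one | O=C1C=C[C@@H](O)C1 | starting material
2 | (S)-4-[(tert-butyldimethylsilyl)oxy]cyclopent-2-en-1-one | O=C1C=C[C@@H](O[Si](C)(C)C(C)(C)C)C1 | intermediate
3 | sodium (3R)-3-[(tert-butyldimethylsilyl)oxy]cyclopenta-1,4-dien-1-olate (cross-conjugated dienolate of 2) | [Na+].[O-]C1=C[C@H](O[Si](C)(C)C(C)(C)C)C=C1 | intermediate
4 | sodium (1S,5R)-5-[(tert-butyldimethylsilyl)oxy]-2-oxocyclopent-3-en-1-olate | O=C1C=C[C@@H](O[Si](C)(C)C(C)(C)C)[C@@H]1[O-].[Na+] | intermediate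
5 | (1S,5R)-5-[(tert-butyldimethylsilyl)oxy]-2-oxocyclopent-3-en-1-yl benzoate (OTBS and OBz trans) | O=C1C=C[C@@H](O[Si](C)(C)C(C)(C)C)[C@@H]1OC(=O)c1ccccc1 | intermediate
6 | ethyl vinyl ether | C=COCC | starting material
7 | (1-ethoxyvinyl)lithium | [Li]C(=C)OCC | intermediate
8 | lithium (1R,4R,5S)-5-(benzoyloxy)-4-[(tert-butyldimethylsilyl)oxy]-1-(1-ethoxyvinyl)cyclopent-2-en-1-olate | C=C(OCC)[C@@]1([O-])C=C[C@@H](O[Si](C)(C)C(C)(C)C)[C@@H]1OC(=O)c1ccccc1.[Li+] | intermediate
9 | (1S,2R,5R)-2-acetyl-5-[(tert-butyldimethylsilyl)oxy]-2-hydroxycyclopent-3-en-1-yl benzoate (acetyl trans to OBz, cis to OTBS) | CC(=O)[C@@]1(O)C=C[C@@H](O[Si](C)(C)C(C)(C)C)[C@@H]1OC(=O)c1ccccc1 | intermediate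
10 | N-benzoyloxy-N-methyl enamine of 9 (ring stereocentres as in 9) | C=C(N(C)OC(=O)c1ccccc1)[C@@]1(O)C=C[C@@H](O[Si](C)(C)C(C)(C)C)[C@@H]1OC(=O)c1ccccc1 | intermediate
11 | N-methyl imine of 12 (ring stereocentres as in 9) | CN=C(COC(=O)c1ccccc1)[C@@]1(O)C=C[C@@H](O[Si](C)(C)C(C)(C)C)[C@@H]1OC(=O)c1ccccc1 | intermediate
12 | (1S,2R,5R)-2-[2-(benzoyloxy)acetyl]-5-[(tert-butyldimethylsilyl)oxy]-2-hydroxycyclopent-3-en-1-yl benzoate | O=C(COC(=O)c1ccccc1)[C@@]1(O)C=C[C@@H](O[Si](C)(C)C(C)(C)C)[C@@H]1OC(=O)c1ccccc1 | intermediate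
13 | (1S,2R,5R)-2-[2-(benzoyloxy)acetyl]-5-[(tert-butyldimethylsilyl)oxy]-2-[(trimethylsilyl)oxy]cyclopent-3-en-1-yl benzoate | O=C(COC(=O)c1ccccc1)[C@@]1(O[Si](C)(C)C)C=C[C@@H](O[Si](C)(C)C(C)(C)C)[C@@H]1OC(=O)c1ccccc1 | intermediate
14 | [(1R,5R,6S)-6-(benzoyloxy)-5-[(tert-butyldimethylsilyl)oxy]-2-oxo-1-[(trimethylsilyl)oxy]cyclohex-3-en-1-yl]methyl benzoate | O=C(OC[C@]1(O[Si](C)(C)C)C(=O)C=C[C@@H](O[Si](C)(C)C(C)(C)C)[C@@H]1OC(=O)c1ccccc1)c1ccccc1 | intermediate
15 | [(1R,5R,6S)-6-(benzoyloxy)-1,5-dihydroxy-2-oxocyclohex-3-en-1-yl]methyl benzoate | O=C(OC[C@]1(O)C(=O)C=C[C@@H](O)[C@@H]1OC(=O)c1ccccc1)c1ccccc1 | target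

## Step count and risks

Total step count: 5. Longest linear sequence: 5 (1 → 2 → 5 → 9 → 12 → 15).

**Step 5 (the new step).**
- Leakage through the cisoid rotamer would give the C1 epimer.
- The strong silyl Lewis acid could ionise the allylic C5–OTBS bond with participation of the trans benzoate.
- It could also enol-silylate C7 or be sequestered by the two ester carbonyls.
- The fallback sets out from 12 and comes back at 15. It leaves the cationic manifold and the ester-bearing substrate altogether. K2CO3 in MeOH (0 °C → rt) removes both benzoates by methanolysis, and the free alkoxide undergoes the classical base-induced, transoid acyloin ring enlargement known from the corticoid side chain. This gives (4R,5S,6R)-4-[(tert-butyldimethylsilyl)oxy]-5,6-dihydroxy-6-(hydroxymethyl)cyclohex-2-en-1-one F1. BzCl (2.2 equiv), pyridine, DMAP, CH2Cl2, −20 °C then esterifies the primary and the secondary hydroxy group but not the tertiary one, giving [(1R,5R,6S)-6-(benzoyloxy)-5-[(tert-butyldimethylsilyl)oxy]-1-hydroxy-2-oxocyclohex-3-en-1-yl]methyl benzoate F2. HF·pyridine converts this to 15.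

**Step 3.**
- The basic vinyllithium may enolise 5, with loss of silanolate, or attack the benzoate.
- The cis alkoxide may pull the benzoyl group onto the tertiary oxygen.
- The OTBS group on the attacked face may erode the facial selectivity.
- The fallback sets out from 5 and comes back at 9. It uses a much less basic acyl-anion equivalent and a separate, neutral unmasking. HC≡CMgBr, LaCl3·2LiCl, THF, −78 °C gives (1S,2S,5R)-5-[(tert-butyldimethylsilyl)oxy]-2-ethynyl-2-hydroxycyclopent-3-en-1-yl benzoate F3. Markovnikov hydration of the terminal alkyne (Hg(OTf)2 5 mol %, H2O, MeCN–CH2Cl2, rt) then gives methyl ketone 9.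

**Step 2.**
- The α′-enolate carries a β-silyloxy leaving group and can collapse to a cyclopentadienone.
- The sulfonimine by-product can also trap the enolate.
- The fallback sets out from 2 and comes back at 5. It avoids any strongly basic enolate by using oxidative α′-acyloxylation of the enone with trivalent manganese (Mn(OAc)3·2H2O, PhCO2H in excess, benzene, reflux with water removal). The benzoate enters anti to OTBS and 5 forms directly. This fallback makes no new compound (F0).

## Further compounds

F1 | step 5 | (4R,5S,6R)-4-[(tert-butyldimethylsilyl)oxy]-5,6-dihydroxy-6-(hydroxymethyl)cyclohex-2-en-1-one | OC[C@]1(O)C(=O)C=C[C@@H](O[Si](C)(C)C(C)(C)C)[C@@H]1O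
F2 | step 5 | [(1R,5R,6S)-6-(benzoyloxy)-5-[(tert-butyldimethylsilyl)oxy]-1-hydroxy-2-oxocyclohex-3-en-1-yl]methyl benzoate | O=C(OC[C@]1(O)C(=O)C=C[C@@H](O[Si](C)(C)C(C)(C)C)[C@@H]1OC(=O)c1ccccc1)c1ccccc1
F3 | step 3 | (1S,2S,5R)-5-[(tert-butyldimethylsilyl)oxy]-2-ethynyl-2-hydroxycyclopent-3-en-1-yl benzoate | C#C[C@@]1(O)C=C[C@@H](O[Si](C)(C)C(C)(C)C)[C@@H]1OC(=O)c1ccccc1
F0 | step 2 | none | none
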